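## Structural features

The target is a (2S)-flavanone: a benzene ring A (C4a, C5, C6, C7, C8, C8a) fused to a dihydropyran-4-one ring C (O1, C2, C3, C4), with a 4-hydroxyphenyl ring B on C2. Ring A is hexasubstituted: C5 carries a hydroxyl hydrogen-bonded to the C4 carbonyl, C6 and C7 carry methoxy groups, C8 carries a prenyl (3-methylbut-2-enyl) chain, and C4a and C8a are the fusion atoms. C2 is the only stereocentre; it is benzylic, bound to O1 and β to the ketone, has no neighbouring centre to relay from, and is erased whenever ring C opens reversibly to the 2'-hydroxychalcone (base, or strong acid acting on the para-oxygenated benzylic C2–O1 bond). The fragile groups are this centre, the trisubstituted prenyl alkene (acid, hydrogenation, electrophiles) and the two free phenols. The real difficulty is twofold: C2 must be created late and enantioselectively in a medium that does not open ring C, and on ring A the two oxygens flanking C4a (O1 and O5) must be told apart while the prenyl chain is placed on C8 and not on oxygen. The key step exploits the fact that, at the chromone oxidation level, C2 is the unsubstituted β-carbon of a flat, achiral vinylogous ester O1–C2=C3–C4=O, so the C2–C1' bond to ring B and the C2 configuration can be made together by face-selective aryl transfer. A second feature, C8 lying para to O5 with both ortho positions of O5 (C6 and C4a) blocked, is used to move the prenyl chain from O5 to C8.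

## Logic of the disconnections

In one sentence, the route is a catalyst-controlled enantioselective conjugate arylation of the achiral, fully substituted 9 with 10. This sentence does not describe the chalcone cyclisation that would be drawn first.

12 to 11: the O–Si bond at C4' is cut. The phenol of ring B is masked only to keep the boron partner well behaved. The forward step must remove silicon without base strong enough to open ring C and without acid strong enough to touch the prenyl alkene.

11 to 9 and 10 (key disconnection): the C2–C1' bond is cut. This removes ring B and the only stereocentre in one stroke and leaves a flat, achiral benzopyranone and a commercial arylboron reagent. The forward step must add the aryl group to one face of C2 under catalyst control, prefer the enone over the prenyl alkene, and run without base so that neither partner nor product opens to a chalcone.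

9 to 6 (through 8 and 7): the C8–CH2 bond of the prenyl chain is cut and the chain is reattached to O5. The C–C bond on a crowded arene becomes an O-alkyl bond, and the free C5 hydroxyl of 9 becomes the anchor of the chain. The forward step is a double [3,3] relay; it demands that the blocked ortho carbons (C6, C4a) pass the chain on to C8 rather than lose it.

6 to 4 and 5: the O5–CH2 bond is cut. This gives a simple phenol and a commercial allylic bromide. The forward step must alkylate the chelated C5 hydroxyl on oxygen.

4 to 3: the O5–CH3 bond is reformed in the retrosynthetic sense, giving a symmetrically protected trimethyl ether. The forward step must cleave only the methoxy group peri to the C4 carbonyl; this is what distinguishes O5 from O6 and O7.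

3 to 1 (through 2): the O1–C2 and C2–C3 bonds are cut, removing C2 as a one-carbon unit. This leaves a commercial acetophenone in which the single free hydroxyl is already the future O1, so O1 and O5 are differentiated from the start. The forward step must add one carbon to the methyl ketone and close ring C onto that hydroxyl.

## Other disconnections considered

Alternative 1: the first that comes to mind. Cut O1–C2 and close ring C by intramolecular oxa-Michael addition of the 2'-hydroxyl of chalcone A1, with a chiral amine–thiourea catalyst or a chalcone isomerase. The chosen plan is preferred for three reasons. A1 has two hydroxyls ortho to the acyl carbon, and closure through the other one would give the 6-prenyl-7,8-dimethoxy regioisomer A2, so an extra protection on a hexasubstituted ring would be needed. The cyclisation is reversible and base-mediated, so the conditions that form C2 can also erase it; small-molecule catalysts are expected to need an extra activating ester on the α-carbon, and an isomerase may not accept the 3'-prenyl-4',5'-dimethoxy pattern. Finally, A1 requires a C-prenylated, fully substituted acetophenone, which is longer to make than 9.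

Alternative 2: cut the C8–CH2 bond on the intact flavanone and form it last by enzymatic Friedel–Crafts prenylation of the prenyl-free flavanone A3 with dimethylallyl diphosphate A4, using an aromatic prenyltransferase of the flavanone 8-dimethylallyltransferase class. Enzymes of this class are expected to recognise a free C7 hydroxyl next to C8. In A3 that oxygen is methylated, which removes the phenol that activates C8 and changes the fit in the pocket. The enzymes are also membrane-bound and need a costly diphosphate donor. The non-enzymatic version on A3 would compete with O-alkylation and put C2 at risk. The sigmatropic relay in the chosen plan makes the same bond by geometry on an achiral chromone.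

Alternative 3: cut the C2–H bond and set C2 by asymmetric 1,4-reduction of flavone A5 (copper hydride with a chiral bisphosphine and a silane, or asymmetric hydrogenation). The β-carbon of A5 carries two donors of similar size (the aryl group and O1), so low reactivity and weak face discrimination are expected. Over-reduction to the flavan-4-ol is a further risk, hydrogenation catalysts would threaten the prenyl alkene, and A5 needs more steps than 9. The chosen plan transfers a carbon group to an unsubstituted β-carbon, where the two faces are clearly different.

Key step: step 5

Assumption: the facial sense of the palladium catalyst with (R)-t-BuPyOx, (R)-4-tert-butyl-2-(pyridin-2-yl)-4,5-dihydro-1,3-oxazole, on chromones is taken to parallel that on 3-substituted cyclic enones, so that the (R)-ligand adds the aryl group to the Re face of C2 and gives (2S); if the sense is opposite, the (S)-ligand is used and nothing else changes. Compounds 1, 5 and 10 are taken as commercial.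

## Steps

Step 1
Reactants: 1 1-(6-hydroxy-2,3,4-trimethoxyphenyl)ethan-1-one
Product: 3 5,6,7-trimethoxy-4H-chromen-4-one, via enaminone 2 (not isolated)
Conditions: DMF-DMA (2 equiv), PhMe, 100 °C; concentrate; then conc. HCl, CH2Cl2, 40 °C
Reagents that add atoms: N,N-dimethylformamide dimethyl acetal, COC(OC)N(C)C
Why: Condensation of the methyl ketone with the amide acetal gives the push–pull enaminone 2; acid then promotes addition of the phenol oxygen to the β-carbon and loss of dimethylamine, the standard enaminone route to 2,3-unsubstituted chromones, and the only free hydroxyl of 1 becomes O1.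

Step 2
Reactants: 3 5,6,7-trimethoxy-4H-chromen-4-one
Product: 4 5-hydroxy-6,7-dimethoxy-4H-chromen-4-one
Conditions: BCl3 (1.2 equiv), CH2Cl2, −78 to 0 °C; then H2O
Reagents that add atoms: none
Why: Chelation-controlled aryl methyl ether cleavage: BCl3 binds the C4 carbonyl and the peri C5 oxygen in a six-membered chelate and chloride removes only that methyl group, while the C6 and C7 ethers lack this assistance at low temperature.

Step 3
Reactants: 4 5-hydroxy-6,7-dimethoxy-4H-chromen-4-one; 5 1-bromo-3-methylbut-2-ene
Product: 6 6,7-dimethoxy-5-[(3-methylbut-2-en-1-yl)oxy]-4H-chromen-4-one
Conditions: K2CO3, DMF, 50 °C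
Reagents that add atoms: none
Why: Williamson etherification: the C5 hydroxyl is the only acidic site, and its potassium phenoxide in DMF should displace the primary allylic bromide on oxygen.

Step 4
Reactants: 6 6,7-dimethoxy-5-[(3-methylbut-2-en-1-yl)oxy]-4H-chromen-4-one
Product: 9 5-hydroxy-6,7-dimethoxy-8-(3-methylbut-2-en-1-yl)-4H-chromen-4-one, via ortho-dienone 7 (not isolated), via para-dienone 8 (not isolated)
Conditions: Eu(fod)3 (10 mol%; fod = 6,6,7,7,8,8,8-heptafluoro-2,2-dimethyloctane-3,5-dionate), PhCl, 100 °C
Reagents that add atoms: none
Why: Aromatic Claisen rearrangement followed by Cope rearrangement (para-Claisen relay): the europium chelate of O5 and the C4 carbonyl accelerates the first [3,3] shift to the blocked ortho carbon C6 to give 7, which cannot enolise and so undergoes a second [3,3] shift to C8 (a first shift to C4a would converge on the same carbon); the double allylic inversion restores the prenyl connectivity, and tautomerisation of 8 gives the chelated phenol 9, with no stereocentre yet present to be harmed by heat.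

Step 5
Reactants: 9 5-hydroxy-6,7-dimethoxy-8-(3-methylbut-2-en-1-yl)-4H-chromen-4-one; 10 [4-(tert-butyldimethylsilyloxy)phenyl]boronic acid
Product: 11 (2S)-2-[4-(tert-butyldimethylsilyloxy)phenyl]-5-hydroxy-6,7-dimethoxy-8-(3-methylbut-2-en-1-yl)-2,3-dihydro-4H-chromen-4-one
Conditions: Pd(OCOCF3)2 (10 mol%), (R)-t-BuPyOx (12 mol%), NH4PF6 (30 mol%), H2O (5 equiv), 10 (2.5 equiv), ClCH2CH2Cl, 60 °C, air
Reagents that add atoms: none
Why: This is the palladium-catalysed asymmetric conjugate addition of an arylboronic acid to a chromone with a pyridine–oxazoline ligand, a known reaction type. Transmetalation of 10 to the cationic divalent palladium complex gives an aryl–palladium species that binds C2=C3 of 9; enantio-determining syn migratory insertion places the aryl group on C2 and palladium on C3, and the palladium enolate is protonated by water, so palladium stays divalent and no β-hydride elimination to a flavone is required. No ring is closed; the step forms the C2–C1' bond and joins ring B to the finished ring A and ring C. C2 is the only new stereocentre and is set by the catalyst: the tert-butyl group of the (R)-ligand blocks one quadrant so that the aryl group is delivered to the Re face of C2, which corresponds to (2S). The step needs chemoselectivity for the enone over the prenyl alkene, which the unactivated, trisubstituted nature of that alkene should secure, and 1,4- over 1,2-addition, which is inherent in the insertion mechanism. The C5–OH to C4=O hydrogen bond lowers the LUMO of the vinylogous ester and should offset the three donor oxygens of ring A. The medium contains no base, so neither 9 nor 11 can open to a chalcone and the new centre should not erode; partial loss of the silyl group would be harmless because step 6 removes it.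

Step 6
Reactants: 11 (2S)-2-[4-(tert-butyldimethylsilyloxy)phenyl]-5-hydroxy-6,7-dimethoxy-8-(3-methylbut-2-en-1-yl)-2,3-dihydro-4H-chromen-4-one
Product: 12 (2S)-5-hydroxy-2-(4-hydroxyphenyl)-6,7-dimethoxy-8-(3-methylbut-2-en-1-yl)-2,3-dihydro-4H-chromen-4-one
Conditions: KHF2 (2 equiv), MeOH, rt
Reagents that add atoms: none
Why: Fluoride-mediated cleavage of the aryl silyl ether; KHF2 in methanol is mildly acidic, so the base-sensitive C2 centre and the prenyl alkene should be untouched and the (2S) configuration set in step 5 is carried into the target.

## Compound list

1 | 1-(6-hydroxy-2,3,4-trimethoxyphenyl)ethan-1-one | CC(=O)c1c(O)cc(OC)c(OC)c1OC | starting material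
2 | (E)-3-(dimethylamino)-1-(6-hydroxy-2,3,4-trimethoxyphenyl)prop-2-en-1-one | CN(C)/C=C/C(=O)c1c(O)cc(OC)c(OC)c1OC | intermediate
3 | 5,6,7-trimethoxy-4H-chromen-4-one | COc1cc2occc(=O)c2c(OC)c1OC | intermediate
4 | 5-hydroxy-6,7-dimethoxy-4H-chromen-4-one | COc1cc2occc(=O)c2c(O)c1OC | intermediate
5 | 1-bromo-3-methylbut-2-ene | CC(C)=CCBr | starting material
6 | 6,7-dimethoxy-5-[(3-methylbut-2-en-1-yl)oxy]-4H-chromen-4-one | COc1cc2occc(=O)c2c(OCC=C(C)C)c1OC | intermediate
7 | 6,7-dimethoxy-6-(2-methylbut-3-en-2-yl)-4H-chromene-4,5(6H)-dione (ortho-dienone, racemic at C6) | O=C1C(OC)(C(C)(C)C=C)C(OC)=CC2=C1C(=O)C=CO2 | intermediate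
8 | 6,7-dimethoxy-8-(3-methylbut-2-en-1-yl)-4H-chromene-4,5(8H)-dione (para-dienone, racemic at C8) | O=C1C(OC)=C(OC)C(CC=C(C)C)C2=C1C(=O)C=CO2 | intermediate
9 | 5-hydroxy-6,7-dimethoxy-8-(3-methylbut-2-en-1-yl)-4H-chromen-4-one | COc1c(OC)c(CC=C(C)C)c2occc(=O)c2c1O | intermediate
10 | [4-(tert-butyldimethylsilyloxy)phenyl]boronic acid | CC(C)(C)[Si](C)(C)Oc1ccc(B(O)O)cc1 | starting material
11 | (2S)-2-[4-(tert-butyldimethylsilyloxy)phenyl]-5-hydroxy-6,7-dimethoxy-8-(3-methylbut-2-en-1-yl)-2,3-dihydro-4H-chromen-4-one | COc1c(O)c2c(c(CC=C(C)C)c1OC)O[C@H](c1ccc(O[Si](C)(C)C(C)(C)C)cc1)CC2=O | intermediate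
12 | (2S)-5-hydroxy-2-(4-hydroxyphenyl)-6,7-dimethoxy-8-(3-methylbut-2-en-1-yl)-2,3-dihydro-4H-chromen-4-one | COc1c(O)c2c(c(CC=C(C)C)c1OC)O[C@H](c1ccc(O)cc1)CC2=O | target

## Step count and least certain steps

Total step count: 6. Longest linear sequence: 6 steps (1 to 12); 5 and 10 enter as commercial partners.

Step 5 (key step). The most likely failure is stalled conversion. The C5-hydroxy/C4-keto unit of 9 can bind the cationic divalent palladium as an O,O-chelate, and insertion into a chromone with three donor oxygens is slow, so protodeboronation of 10 may outrun the addition. The fallback masks O5 with the prenyl group itself and moves the relay to the end. It sets out from 6, which is arylated with 10 under the conditions of step 5 to give (2S)-2-[4-(tert-butyldimethylsilyloxy)phenyl]-6,7-dimethoxy-5-[(3-methylbut-2-en-1-yl)oxy]-2,3-dihydro-4H-chromen-4-one F1. The prenyl ether of F1 is then relayed from O5 to C8 with Eu(fod)3 in chloroform at 60 °C, and the route is rejoined at 11.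

Step 4. The first [3,3] shift must build a quaternary carbon at a blocked ortho position, so fragmentation of the prenyl ether (loss of the chain as isoprene, returning 4) may compete, or the relay may stall before the second shift. The fallback replaces the sigmatropic relay by cross-coupling. It sets out from 4, which is iodinated with N-iodosuccinimide at C8, the only unsubstituted carbon of ring A, to give 5-hydroxy-8-iodo-6,7-dimethoxy-4H-chromen-4-one F2. Stille coupling of F2 with allyltributylstannane and Pd(PPh3)4 gives 5-hydroxy-6,7-dimethoxy-8-(prop-2-en-1-yl)-4H-chromen-4-one F3. Cross-metathesis of F3 with 2-methylbut-2-ene and the second-generation Grubbs catalyst RuCl2(H2IMes)(PCy3)(=CHPh) rejoins the route at 9.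

Step 2. Over-cleavage is the likely problem: once the C5 borate has formed it can direct a second cleavage at the neighbouring C6 methoxy group, giving mixtures. The fallback overshoots on purpose and then corrects. It sets out from 3, which is treated with excess BBr3 to give 5,6-dihydroxy-7-methoxy-4H-chromen-4-one F4. The non-chelated C6 hydroxyl of F4 is more nucleophilic than the chelated C5 hydroxyl and is methylated selectively with one equivalent of MeI and K2CO3 in DMF, rejoining the route at 4.

Step 6. The C2 configuration could erode by reversible opening of ring C if the fluoride medium becomes basic, and cleavage may be slow under the mild conditions chosen to avoid this. The fallback removes the protecting group from the plan. It sets out from 9, which is arylated under the conditions of step 5 with unprotected (4-hydroxyphenyl)boronic acid, and arrives directly at 12; no new compound arises on this way (F0).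

## Further compounds

F1 | step 5 | (2S)-2-[4-(tert-butyldimethylsilyloxy)phenyl]-6,7-dimethoxy-5-[(3-methylbut-2-en-1-yl)oxy]-2,3-dihydro-4H-chromen-4-one | COc1cc2c(c(OCC=C(C)C)c1OC)C(=O)C[C@@H](c1ccc(O[Si](C)(C)C(C)(C)C)cc1)O2
F2 | step 4 | 5-hydroxy-8-iodo-6,7-dimethoxy-4H-chromen-4-one | COc1c(OC)c(I)c2occc(=O)c2c1O
F3 | step 4 | 5-hydroxy-6,7-dimethoxy-8-(prop-2-en-1-yl)-4H-chromen-4-one | COc1c(OC)c(CC=C)c2occc(=O)c2c1O
F4 | step 2 | 5,6-dihydroxy-7-methoxy-4H-chromen-4-one | COc1cc2occc(=O)c2c(O)c1O
F0 | step 6 | none | none
A1 | alternative 1 | (E)-1-[2,6-dihydroxy-3,4-dimethoxy-5-(3-methylbut-2-en-1-yl)phenyl]-3-(4-hydroxyphenyl)prop-2-en-1-one | COc1c(O)c(C(=O)/C=C/c2ccc(O)cc2)c(O)c(CC=C(C)C)c1OC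
A2 | alternative 1 | (2S)-5-hydroxy-2-(4-hydroxyphenyl)-7,8-dimethoxy-6-(3-methylbut-2-en-1-yl)-2,3-dihydro-4H-chromen-4-one | COc1c(OC)c2c(c(O)c1CC=C(C)C)C(=O)C[C@@H](c1ccc(O)cc1)O2
A3 | alternative 2 | (2S)-5-hydroxy-2-(4-hydroxyphenyl)-6,7-dimethoxy-2,3-dihydro-4H-chromen-4-one | COc1cc2c(c(O)c1OC)C(=O)C[C@@H](c1ccc(O)cc1)O2
A4 | alternative 2 | dimethylallyl diphosphate | CC(C)=CCOP(O)(=O)OP(O)(O)=O
A5 | alternative 3 | 5-hydroxy-2-(4-hydroxyphenyl)-6,7-dimethoxy-8-(3-methylbut-2-en-1-yl)-4H-chromen-4-one | COc1c(O)c2c(c(CC=C(C)C)c1OC)oc(-c1ccc(O)cc1)cc2=O
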